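## Structural features

Target 33 is an ent-labdane: a trans-fused decalin (rings A and B) with a gem-dimethyl group at C4, an equatorial secondary alcohol at C3 (R), an angular methyl on the quaternary C10, an equatorial formyl group (C17) on C8, and on C9 an equatorial C11–C12 tether that ends in a (Z)-β-methyl enoate (C13=C14, methyl ester C15, methyl C16). Four of the five stereocentres (C8, C9, C10, C5) are contiguous around ring B, and the fifth (C3) is separated from C5 only by the quaternary C4. Every ring substituent except the axial C10 methyl is equatorial, so the relative configuration is the thermodynamically relaxed one. The fragile groups are the C17 aldehyde (epimerisable α-CH, easily over-oxidised), the trisubstituted Z-enoate (isomerisable, and reducible by dissolving metals) and the free C3 hydroxyl beside a neopentyl centre. The real difficulty is the quaternary C10 flanked by C9 and C5, combined with three oxygen functions at three oxidation levels and a defined olefin geometry. The key step uses the fact that C3–O, one C4 methyl, C5 and C10 with its methyl map onto a 2,4-dimethylphenol whose meta carbon C5 carries the C6–C9 chain. The para carbon C10 of the phenolate can then close ring B onto C9 and become quaternary in the same event, leaving a vinyl group (C11=C12) on C9 for the side chain.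

## Logic of the disconnections

33 ⇒ 32 ⇒ 31. Only the oxidation level and protection of C17 change. The epimerisable aldehyde is unmasked last, so C8 is never exposed to base as an aldehyde. This demands a primary-selective oxidation of 32 in the presence of the C3 hydroxyl and a desilylation of 31 that spares the Z-enoate.

31 ⇒ 27 + 29 (through 30). The C12–C13 sp3–sp2 bond is cut. The Z geometry is bought in 29 and transferred with retention, and the vinyl group of 27 becomes the C12 nucleophile by hydroboration. One step therefore attaches C13–C16 complete with geometry. The demand is anti-Markovnikov hydroboration beside a free hydroxyl and a coupling that does not scramble the olefin. 29 ⇒ 28 cuts C13–I; anti hydroiodination of the ynoate sets the geometry.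

27 ⇒ 26 ⇒ 24 (through 25). The C3–H bond, one C4–CH3 bond and the C5–H bond are removed. Reductive methylation of the enone sets the trans fusion (C5) and completes the gem-dimethyl group in one operation, and hydride reduction then sets C3. The demand is a regiodefined enolate 25 and survival of the vinyl group and silyl ether under dissolving-metal conditions.

24 ⇒ 23. The C1=C2 unsaturation is put back. The demand on the forward step is reduction of the less substituted enone olefin only, leaving C4=C5 and the vinyl group.

23 ⇒ 22 (key disconnection). The C9–C10 bond is cut; ring B opens and ring A becomes an aromatic phenol. This removes the quaternary centre and the C9 stereocentre and leaves only C8 in an acyclic chain on a flat arene. The forward step must deliver para (C10) rather than ortho (C4) attack, closure at C9 rather than C12, and the all-equatorial diastereomer.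

22 ⇒ 21 ⇒ 20 ⇒ 19. These are functional-group changes: the phenol is unmasked, the C12–O carbonate bond is cut, and the C12 ester is the precursor of the allylic alcohol. The aryl silyl ether must be cleaved in the presence of the alkyl silyl ether and the carbonate.

19 ⇒ 16 + 17 (through 18). The C9=C11 olefin is cut. A stabilised ylide gives the E geometry, and 18 must not epimerise at C8, so it is made and consumed in one flask.

16 ⇒ 15 ⇒ 14 ⇒ 12 (through 13). The C9–N acyl bond (reductive removal of the auxiliary) and the C8–C17 bond (hydroxymethylation of an auxiliary-bound enolate) are cut. This is where C8, the only stereocentre not made in the key step or after it, is introduced with reagent control.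

12 ⇒ 9 + 10 (through 11), and 9 ⇒ 8 ⇒ 6 + 7. The N–acyl bond and the aryl–alkyl bond C5–C6 are cut. The coupling must work at a bromide flanked by two methyl groups.

6 ⇒ 5 ⇒ 3 (through 4) ⇒ 2 ⇒ 1. The O–Si bond, then C–O traced back to C–N and C–H. Nitration of 1 is directed by both methyl groups to the position that becomes C3.

## Other disconnections considered

Alternative 1: The cut is in the side chain at C12–C13 and C14–C15, with the whole bicyclic core taken from the natural ent-labdane andrographolide A1. In the forward key step a C12 alkylcopper derived from A1 would add syn across a three-carbon terminal alkyne, and the (Z)-alkenylcopper would be acylated by a chloroformate to give A2.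
- In favour: C3, C5, C9 and C10 arrive with the correct absolute configuration, the Z-enoate is made stereospecifically in one pot, and the count from A1 would probably be below the 22 steps of the chosen route. On certainty of the ring stereocentres and on step economy it is the better plan; on stereospecificity of the enoate construction it is the equal of step 20.
- Against: A1 has a C19 hydroxyl that must be removed at a neopentyl carbon. Hydroboration of its exocyclic C8=C17 olefin is expected from the face opposite the C10 methyl, giving the axial C17 epimer, so an oxidation/epimerisation detour is needed. The hydroxybutenolide must be degraded to a C12 halide while three hydroxyls are differentiated. A primary organocopper beside an acetal and a silyl ether is less forgiving than a borane.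
- Comparison: both plans end with a stereoretentive sp3–sp2 union. Alternative 1 carries no risk at the quaternary centre, but it degrades a natural product instead of constructing the skeleton, which is why it was not taken as the total synthesis.

Alternative 2: Both rings are cut at C5–C10 and C8–C9, which unravels the decalin to the acyclic ester A3. A3 has three C=C bonds (the 2E-enoate and the 8E,10E-diene), so it is correctly a trienoate rather than a tetraenoate. Heating or Lewis-acid activation should bring the C9=C10 enoate onto the C5=C6–C7=C8 diene through the ester-endo transition state, with the tether in a chair and the C3 silyloxy group equatorial, to give the trans-fused octalin A4.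
- In favour: one step makes two rings, two C–C bonds and four stereocentres; the gem-dimethyl group and the C3 oxygen are present from the start; no dissolving-metal step is needed. In complexity gained per step it is the better plan.
- Against: the dienophile is a β,β-disubstituted enoate that must create the quaternary C10, and the diene terminus C5 is neopentyl, so the cycloaddition is expected to be slow with unassured endo/exo and facial preferences. A4 has the C8 group axial and must be epimerised through the aldehyde, C6=C7 must be hydrogenated, and C11 arrives as an ester, so C12–C16 and the Z-olefin still have to be attached.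
- Comparison: the stereochemical risk is of the same order (one unsecured selectivity in each plan), and the mechanism is simpler (one uncatalysed pericyclic event). The sequence after the key step would be clearly longer than the seven steps that follow step 15.

Alternative 3: The cuts are C9–C11 and C1–C10 on a preformed ring B enone A5. A but-3-enyl copper reagent should add to C9 anti to the C8 substituent, and the C10 enolate should be trapped by an α-silyl vinyl ketone anti to the new C9 group, giving the 1,5-diketone A6. Aldol condensation would then close ring A to a 4-methyl enone of the same type as 24, so steps 17 and 18 could be taken over unchanged.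
- In favour: both stereochemical events are of a firmly established kind, there is no ortho/para question, and C10 is made by enolate alkylation. On reliability of the ring-forming steps it is the better plan; on the ring A endgame it is the equal.
- Against: A5 must first be made enantioenriched. The butenyl group supplies C11–C13 and the future C16 but neither C14/C15 nor the olefin geometry, so a C13 methyl ketone (after Wacker oxidation) would have to be olefinated Z-selectively, which is the weak transformation for methyl ketones. Ring A is assembled from three pieces instead of being bought as an arene.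
- Comparison: step economy would be close. The chosen plan keeps a vinyl group on C9, which lets the Z-enoate be attached as a preformed unit; with a vinyl copper reagent this alternative would converge on 24.

Key step: step 15

Remark: labdane numbering is used for the skeletal carbons of all intermediates; TBS = tert-butyl(dimethyl)silyl, TIPS = tri(propan-2-yl)silyl.
Remark: C8 keeps one spatial arrangement from 14 to 33; it is designated R in 14, 15 and 18 and S elsewhere only because the CIP ranking of C9 changes.
Remark: no ring substituent can favour C10 over C4 (C1 is ortho to C10 and para to C4, C2 is meta to both), so the constitution of 22 is kept and regiocontrol is sought from the cation-free phenolate, the ligand and dilution.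
Remark: 7 is assumed to be bought as its commercial 0.5 M THF solution.

## Route

Step 1
Reactants: 1 2-bromo-1,3-dimethylbenzene
Product: 2 2-bromo-1,3-dimethyl-4-nitrobenzene
Conditions: HNO3 (1.1 equiv), H2SO4, AcOH, 0 °C → rt
Reagents that add atoms: nitric acid, O[N+](=O)[O-]
Why: Electrophilic aromatic nitration; the position ortho to one methyl and para to the other is the most activated and is not flanked by bromine, so mononitration is expected there.

Step 2
Reactants: 2 2-bromo-1,3-dimethyl-4-nitrobenzene
Product: 3 3-bromo-2,4-dimethylaniline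
Conditions: Fe powder, NH4Cl, EtOH/H2O, 80 °C
Reagents that add atoms: none
Why: Béchamp-type reduction of the nitro group by iron under nearly neutral conditions, which leaves the aryl bromide untouched.

Step 3
Reactants: 3 3-bromo-2,4-dimethylaniline
Product: 5 3-bromo-2,4-dimethylphenol, via arenediazonium hydrogensulfate 4 (not isolated)
Conditions: NaNO2, H2SO4 (aq), 0 °C; then H2SO4 (aq), 100 °C
Reagents that add atoms: water, O
Why: Diazotisation followed by thermal hydrolysis of the diazonium salt (loss of N2, capture of the aryl cation by water); the strongly acidic medium suppresses azo coupling and cyclisation onto the ortho methyl group.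

Step 4
Reactants: 5 3-bromo-2,4-dimethylphenol
Product: 6 (3-bromo-2,4-dimethylphenoxy)tri(propan-2-yl)silane
Conditions: i-Pr3SiCl, imidazole, DMF, rt
Reagents that add atoms: chlorotri(propan-2-yl)silane, CC(C)[Si](Cl)(C(C)C)C(C)C
Why: Silylation of the phenol; the bulky silyl ether is chosen because it should withstand the organozinc reagent, LiOH, TiCl4 and hydrides and can later be removed by fluoride faster than an alkyl silyl ether.

Step 5
Reactants: 6 (3-bromo-2,4-dimethylphenoxy)tri(propan-2-yl)silane; 7 (4-ethoxy-4-oxobutyl)zinc bromide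
Product: 8 ethyl 4-{2,6-dimethyl-3-[tri(propan-2-yl)silyloxy]phenyl}butanoate
Conditions: Pd(OAc)2 (2 mol%), SPhos (4 mol%), THF, 50 °C
Reagents that add atoms: none
Why: Negishi sp2–sp3 coupling; the bulky electron-rich biarylphosphine promotes oxidative addition and reductive elimination at the di-ortho-substituted bromide, and the ester is inert to the alkylzinc halide.

Step 6
Reactants: 8 ethyl 4-{2,6-dimethyl-3-[tri(propan-2-yl)silyloxy]phenyl}butanoate
Product: 9 4-{2,6-dimethyl-3-[tri(propan-2-yl)silyloxy]phenyl}butanoic acid
Conditions: LiOH·H2O, THF/MeOH/H2O, rt; then 1 M HCl to pH 3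
Reagents that add atoms: lithium hydroxide, [Li+].[OH-]
Why: Saponification of the ethyl ester; the hindered aryl silyl ether (ortho methyl, three isopropyl groups) is expected to survive LiOH at room temperature.

Step 7
Reactants: 9 4-{2,6-dimethyl-3-[tri(propan-2-yl)silyloxy]phenyl}butanoic acid; 10 (4S)-4-benzyl-1,3-oxazolidin-2-one
Product: 12 (4S)-4-benzyl-3-(4-{2,6-dimethyl-3-[tri(propan-2-yl)silyloxy]phenyl}butanoyl)-1,3-oxazolidin-2-one, via mixed pivalic anhydride 11 (not isolated)
Conditions: t-BuCOCl, Et3N, THF, −20 °C; then LiCl, 10, −20 °C → rt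
Reagents that add atoms: none
Why: N-Acylation of the oxazolidinone through the mixed anhydride under LiCl/Et3N activation; attack occurs at the less hindered carbonyl of the anhydride.

Step 8
Reactants: 12 (4S)-4-benzyl-3-(4-{2,6-dimethyl-3-[tri(propan-2-yl)silyloxy]phenyl}butanoyl)-1,3-oxazolidin-2-one
Product: 14 (4S)-4-benzyl-3-[(2R)-4-{2,6-dimethyl-3-[tri(propan-2-yl)silyloxy]phenyl}-2-(hydroxymethyl)butanoyl]-1,3-oxazolidin-2-one, via trichlorotitanium enolate 13 (not isolated)
Conditions: TiCl4 (1.05 equiv), i-Pr2NEt, CH2Cl2, 0 °C; then 1,3,5-trioxane, TiCl4 (1.05 equiv), 0 °C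
Reagents that add atoms: 1,3,5-trioxane, C1OCOCO1
Why: Auxiliary-controlled aldol-type hydroxymethylation: the chelated (Z)-titanium enolate 13 is attacked by TiCl4-activated formaldehyde on the face opposite the benzyl group, which sets C8 (2R in 14).

Step 9
Reactants: 14 (4S)-4-benzyl-3-[(2R)-4-{2,6-dimethyl-3-[tri(propan-2-yl)silyloxy]phenyl}-2-(hydroxymethyl)butanoyl]-1,3-oxazolidin-2-one
Product: 15 (4S)-4-benzyl-3-[(2R)-2-{[tert-butyl(dimethyl)silyl]oxymethyl}-4-{2,6-dimethyl-3-[tri(propan-2-yl)silyloxy]phenyl}butanoyl]-1,3-oxazolidin-2-one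
Conditions: t-BuMe2SiCl, imidazole, DMF, rt
Reagents that add atoms: tert-butylchlorodimethylsilane, CC(C)(C)[Si](C)(C)Cl
Why: Silylation of the primary alcohol; this ether blocks retro-aldol cleavage and is stable to every later step up to step 21, including Li/NH3.

Step 10
Reactants: 15 (4S)-4-benzyl-3-[(2R)-2-{[tert-butyl(dimethyl)silyl]oxymethyl}-4-{2,6-dimethyl-3-[tri(propan-2-yl)silyloxy]phenyl}butanoyl]-1,3-oxazolidin-2-one
Product: 16 (2S)-2-{[tert-butyl(dimethyl)silyl]oxymethyl}-4-{2,6-dimethyl-3-[tri(propan-2-yl)silyloxy]phenyl}butan-1-ol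
Conditions: LiBH4, MeOH (1 equiv), THF, 0 °C
Reagents that add atoms: none
Why: Reductive cleavage of the N-acyl oxazolidinone at the exocyclic carbonyl; the auxiliary is released and C8 is not epimerised.

Step 11
Reactants: 16 (2S)-2-{[tert-butyl(dimethyl)silyl]oxymethyl}-4-{2,6-dimethyl-3-[tri(propan-2-yl)silyloxy]phenyl}butan-1-ol; 17 ethyl 2-(triphenylphosphoranylidene)acetate
Product: 19 ethyl (2E,4S)-4-{[tert-butyl(dimethyl)silyl]oxymethyl}-6-{2,6-dimethyl-3-[tri(propan-2-yl)silyloxy]phenyl}hex-2-enoate, via aldehyde 18 (not isolated)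
Conditions: (COCl)2, DMSO, CH2Cl2, −78 °C; Et3N; then 17, −78 °C → rt
Reagents that add atoms: none
Why: Swern oxidation followed in the same flask by Wittig olefination; the α-branched β-silyloxy aldehyde 18 is consumed without isolation, which limits epimerisation at C8 and β-elimination, and the stabilised ylide gives the E-enoate.

Step 12
Reactants: 19 ethyl (2E,4S)-4-{[tert-butyl(dimethyl)silyl]oxymethyl}-6-{2,6-dimethyl-3-[tri(propan-2-yl)silyloxy]phenyl}hex-2-enoate
Product: 20 (2E,4S)-4-{[tert-butyl(dimethyl)silyl]oxymethyl}-6-{2,6-dimethyl-3-[tri(propan-2-yl)silyloxy]phenyl}hex-2-en-1-ol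
Conditions: i-Bu2AlH (2.5 equiv), CH2Cl2, −78 °C
Reagents that add atoms: none
Why: 1,2-Reduction of the enoate to the allylic alcohol at low temperature; the olefin and both silyl ethers are unaffected.

Step 13
Reactants: 20 (2E,4S)-4-{[tert-butyl(dimethyl)silyl]oxymethyl}-6-{2,6-dimethyl-3-[tri(propan-2-yl)silyloxy]phenyl}hex-2-en-1-ol
Product: 21 (2E,4S)-4-{[tert-butyl(dimethyl)silyl]oxymethyl}-6-{2,6-dimethyl-3-[tri(propan-2-yl)silyloxy]phenyl}hex-2-en-1-yl methyl carbonate
Conditions: ClCO2Me, pyridine, CH2Cl2, 0 °C
Reagents that add atoms: methyl chloroformate, COC(=O)Cl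
Why: Acylation of the primary allylic alcohol to the methyl carbonate, the leaving group that will release its own base in step 15.

Step 14
Reactants: 21 (2E,4S)-4-{[tert-butyl(dimethyl)silyl]oxymethyl}-6-{2,6-dimethyl-3-[tri(propan-2-yl)silyloxy]phenyl}hex-2-en-1-yl methyl carbonate
Product: 22 (2E,4S)-4-{[tert-butyl(dimethyl)silyl]oxymethyl}-6-(3-hydroxy-2,6-dimethylphenyl)hex-2-en-1-yl methyl carbonate
Conditions: Bu4NF (1.1 equiv), AcOH (1.1 equiv), THF, 0 °C
Reagents that add atoms: none
Why: Fluoride cleaves the aryl O–Si bond much faster than the primary alkyl O–Si bond because phenoxide is the better leaving group from pentacoordinate silicon; acetic acid buffers the phenoxide so the carbonate is not attacked.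

Step 15
Reactants: 22 (2E,4S)-4-{[tert-butyl(dimethyl)silyl]oxymethyl}-6-(3-hydroxy-2,6-dimethylphenyl)hex-2-en-1-yl methyl carbonate
Product: 23 (4aS,5R,6S)-6-{[tert-butyl(dimethyl)silyl]oxymethyl}-5-ethenyl-1,4a-dimethyl-5,6,7,8-tetrahydronaphthalen-2(4aH)-one
Conditions: Pd2(dba)3·CHCl3 (2.5 mol%), DACH-phenyl bisphosphine ligand (7.5 mol%, enantiomer chosen to match the C8 bias), CH2Cl2 (0.01 M), rt
Reagents that add atoms: none
Why: Proposed new method: zerovalent palladium ionises the allylic carbonate of 22 with loss of CO2, the methoxide set free deprotonates the phenol, and the para carbon C10 of the phenolate attacks the internal terminus C9 of the π-allyl cation on the face opposite the metal; the closest known reaction type is the palladium- or iridium-catalysed intramolecular allylic dearomatisation of para-tethered phenols to spirocyclohexadienones (with the base-mediated Ar2-6 phenolate closure as classical analogue), here extended to a meta tether and a methyl-bearing para carbon so that a fused ring results. Ring B is closed in a 6-exo mode on the allyl unit through a chair-like transition state, and closure at C12 would need an eight-membered ring. C9 is controlled by the C8 silyloxymethyl group, which sits equatorial and places the remainder of the allyl unit equatorial and trans to it, and by the ligand, which can choose between the two allyl faces because they interconvert through an η1 complex at the CH2 terminus C12. C10 follows from C9, since in the chair the tether allows bond formation on only one arene face and the methyl group is pushed to the other, axial, side. The step needs para attack at C10 to beat ortho attack at C4, which would close a ring of the same size: the larger HOMO coefficient of a cation-free phenolate at the para carbon, the lower congestion at C10 (flanked by C1–H, whereas C4 is flanked by the solvated oxygen) and the possibility that zerovalent palladium re-ionises a kinetically formed linear dienone and funnels it to the more stable cross-conjugated isomer all point the same way, but none of this is guaranteed. O-Allylation is excluded geometrically because it would give a meta-bridged ether, and high dilution suppresses intermolecular allylation at the free C2 position.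

Step 16
Reactants: 23 (4aS,5R,6S)-6-{[tert-butyl(dimethyl)silyl]oxymethyl}-5-ethenyl-1,4a-dimethyl-5,6,7,8-tetrahydronaphthalen-2(4aH)-one
Product: 24 (4aS,5R,6S)-6-{[tert-butyl(dimethyl)silyl]oxymethyl}-5-ethenyl-1,4a-dimethyl-4,4a,5,6,7,8-hexahydronaphthalen-2(3H)-one
Conditions: [(Ph3P)CuH]6 (0.4 equiv), H2O (3 equiv), PhMe, rt
Reagents that add atoms: none
Why: Conjugate reduction by the phosphine copper hydride: hydride goes to the less substituted β-carbon C1, the tetrasubstituted C4=C5 enone and the isolated vinyl group are not reduced by this reagent, and water protonates the copper enolate at C2.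

Step 17
Reactants: 24 (4aS,5R,6S)-6-{[tert-butyl(dimethyl)silyl]oxymethyl}-5-ethenyl-1,4a-dimethyl-4,4a,5,6,7,8-hexahydronaphthalen-2(3H)-one
Product: 26 (4aS,5R,6S,8aS)-6-{[tert-butyl(dimethyl)silyl]oxymethyl}-5-ethenyl-1,1,4a-trimethyloctahydronaphthalen-2(1H)-one, via lithium enolate 25 (not isolated)
Conditions: Li (2.5 equiv), t-BuOH (1.0 equiv), NH3 (l)/THF, −78 °C; isoprene; then MeI, −78 → −33 °C
Reagents that add atoms: iodomethane, CI
Why: Dissolving-metal reduction of the enone with alkylation of the resulting enolate (reductive alkylation): axial protonation of C5 anti to the C10 methyl gives the trans ring fusion, and the regiodefined enolate 25 is methylated at C4 to complete the gem-dimethyl group. The isolated vinyl group and the silyl ether are inert to Li/NH3.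

Step 18
Reactants: 26 (4aS,5R,6S,8aS)-6-{[tert-butyl(dimethyl)silyl]oxymethyl}-5-ethenyl-1,1,4a-trimethyloctahydronaphthalen-2(1H)-one
Product: 27 (2R,4aS,5R,6S,8aS)-6-{[tert-butyl(dimethyl)silyl]oxymethyl}-5-ethenyl-1,1,4a-trimethyldecahydronaphthalen-2-ol
Conditions: NaBH4, MeOH, 0 °C
Reagents that add atoms: none
Why: Hydride attacks the C3 ketone along the axial trajectory from the face opposite the axial C4 and C10 methyl groups, so the equatorial (3R) alcohol is the expected major isomer.

Step 19
Reactants: 28 methyl but-2-ynoate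
Product: 29 methyl (2Z)-3-iodobut-2-enoate
Conditions: NaI, AcOH, 110 °C
Reagents that add atoms: sodium iodide, [Na+].[I-]
Why: Conjugate addition of iodide to the ynoate with anti protonation gives the (Z)-β-iodo enoate, in which iodine and the ester are cis.

Step 20
Reactants: 27 (2R,4aS,5R,6S,8aS)-6-{[tert-butyl(dimethyl)silyl]oxymethyl}-5-ethenyl-1,1,4a-trimethyldecahydronaphthalen-2-ol; 29 methyl (2Z)-3-iodobut-2-enoate
Product: 31 methyl (2Z)-5-[(1R,2S,4aS,6R,8aS)-2-{[tert-butyl(dimethyl)silyl]oxymethyl}-6-hydroxy-5,5,8a-trimethyldecahydronaphthalen-1-yl]-3-methylpent-2-enoate, via B-alkyl-9-borabicyclononane 30 (not isolated)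
Conditions: 9-BBN (2.5 equiv), THF, 0 °C → rt; then K3PO4 (aq), 29, Pd(dppf)Cl2 (5 mol%), AsPh3, DMF, rt
Reagents that add atoms: none
Why: Anti-Markovnikov hydroboration of the monosubstituted olefin by 9-BBN (the excess allows for the free hydroxyl), then B-alkyl Suzuki–Miyaura coupling with the vinyl iodide, which proceeds with retention and so transfers the Z geometry of 29 to C13=C14.

Step 21
Reactants: 31 methyl (2Z)-5-[(1R,2S,4aS,6R,8aS)-2-{[tert-butyl(dimethyl)silyl]oxymethyl}-6-hydroxy-5,5,8a-trimethyldecahydronaphthalen-1-yl]-3-methylpent-2-enoate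
Product: 32 methyl (2Z)-5-[(1R,2S,4aS,6R,8aS)-6-hydroxy-2-(hydroxymethyl)-5,5,8a-trimethyldecahydronaphthalen-1-yl]-3-methylpent-2-enoate
Conditions: HF·pyridine, pyridine, THF, 0 °C → rt
Reagents that add atoms: none
Why: Buffered acidic fluoride cleaves the primary silyl ether; the methyl ester, the Z-olefin and the C3 alcohol are stable to these conditions.

Step 22
Reactants: 32 methyl (2Z)-5-[(1R,2S,4aS,6R,8aS)-6-hydroxy-2-(hydroxymethyl)-5,5,8a-trimethyldecahydronaphthalen-1-yl]-3-methylpent-2-enoate
Product: 33 methyl (2Z)-5-[(1R,2S,4aS,6R,8aS)-2-formyl-6-hydroxy-5,5,8a-trimethyldecahydronaphthalen-1-yl]-3-methylpent-2-enoate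
Conditions: TEMPO (10 mol%), PhI(OAc)2, CH2Cl2, rt
Reagents that add atoms: none
Why: Oxoammonium (TEMPO) oxidation with PhI(OAc)2 as terminal oxidant is selective for the primary over the hindered secondary alcohol and stops at the aldehyde without epimerising conditions; the equatorial C8 aldehyde is also the thermodynamically preferred epimer.

## Compound list

1 | 2-bromo-1,3-dimethylbenzene | Cc1cccc(C)c1Br | starting material
2 | 2-bromo-1,3-dimethyl-4-nitrobenzene | Cc1ccc([N+](=O)[O-])c(C)c1Br | intermediate
3 | 3-bromo-2,4-dimethylaniline | Cc1ccc(N)c(C)c1Br | intermediate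
4 | 3-bromo-2,4-dimethylbenzenediazonium hydrogensulfate | Cc1ccc([N+]#N)c(C)c1Br.OS(=O)(=O)[O-] | intermediate
5 | 3-bromo-2,4-dimethylphenol | Cc1ccc(O)c(C)c1Br | intermediate
6 | (3-bromo-2,4-dimethylphenoxy)tri(propan-2-yl)silane | Cc1ccc(O[Si](C(C)C)(C(C)C)C(C)C)c(C)c1Br | intermediate
7 | (4-ethoxy-4-oxobutyl)zinc bromide | CCOC(=O)CCC[Zn]Br | starting material
8 | ethyl 4-{2,6-dimethyl-3-[tri(propan-2-yl)silyloxy]phenyl}butanoate | CCOC(=O)CCCc1c(C)ccc(O[Si](C(C)C)(C(C)C)C(C)C)c1C | intermediate
9 | 4-{2,6-dimethyl-3-[tri(propan-2-yl)silyloxy]phenyl}butanoic acid | OC(=O)CCCc1c(C)ccc(O[Si](C(C)C)(C(C)C)C(C)C)c1C | intermediate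
10 | (4S)-4-benzyl-1,3-oxazolidin-2-one | O=C1N[C@@H](Cc2ccccc2)CO1 | starting material
11 | 4-{2,6-dimethyl-3-[tri(propan-2-yl)silyloxy]phenyl}butanoic 2,2-dimethylpropanoic anhydride | CC(C)(C)C(=O)OC(=O)CCCc1c(C)ccc(O[Si](C(C)C)(C(C)C)C(C)C)c1C | intermediate
12 | (4S)-4-benzyl-3-(4-{2,6-dimethyl-3-[tri(propan-2-yl)silyloxy]phenyl}butanoyl)-1,3-oxazolidin-2-one | O=C(CCCc1c(C)ccc(O[Si](C(C)C)(C(C)C)C(C)C)c1C)N1C(=O)OC[C@@H]1Cc1ccccc1 | intermediate
13 | trichlorotitanium (Z)-enolate of 12 (O-bound at the exocyclic acyl oxygen) | Cl[Ti](Cl)(Cl)O/C(=C\CCc1c(C)ccc(O[Si](C(C)C)(C(C)C)C(C)C)c1C)N1C(=O)OC[C@@H]1Cc1ccccc1 | intermediate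
14 | (4S)-4-benzyl-3-[(2R)-4-{2,6-dimethyl-3-[tri(propan-2-yl)silyloxy]phenyl}-2-(hydroxymethyl)butanoyl]-1,3-oxazolidin-2-one | Cc1ccc(O[Si](C(C)C)(C(C)C)C(C)C)c(C)c1CC[C@H](CO)C(=O)N1C(=O)OC[C@@H]1Cc1ccccc1 | intermediate
15 | (4S)-4-benzyl-3-[(2R)-2-{[tert-butyl(dimethyl)silyl]oxymethyl}-4-{2,6-dimethyl-3-[tri(propan-2-yl)silyloxy]phenyl}butanoyl]-1,3-oxazolidin-2-one | Cc1ccc(O[Si](C(C)C)(C(C)C)C(C)C)c(C)c1CC[C@H](CO[Si](C)(C)C(C)(C)C)C(=O)N1C(=O)OC[C@@H]1Cc1ccccc1 | intermediate
16 | (2S)-2-{[tert-butyl(dimethyl)silyl]oxymethyl}-4-{2,6-dimethyl-3-[tri(propan-2-yl)silyloxy]phenyl}butan-1-ol | Cc1ccc(O[Si](C(C)C)(C(C)C)C(C)C)c(C)c1CC[C@H](CO[Si](C)(C)C(C)(C)C)CO | intermediate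
17 | ethyl 2-(triphenylphosphoranylidene)acetate | CCOC(=O)C=P(c1ccccc1)(c1ccccc1)c1ccccc1 | starting material
18 | (2R)-2-{[tert-butyl(dimethyl)silyl]oxymethyl}-4-{2,6-dimethyl-3-[tri(propan-2-yl)silyloxy]phenyl}butanal | Cc1ccc(O[Si](C(C)C)(C(C)C)C(C)C)c(C)c1CC[C@H](CO[Si](C)(C)C(C)(C)C)C=O | intermediate
19 | ethyl (2E,4S)-4-{[tert-butyl(dimethyl)silyl]oxymethyl}-6-{2,6-dimethyl-3-[tri(propan-2-yl)silyloxy]phenyl}hex-2-enoate | Cc1ccc(O[Si](C(C)C)(C(C)C)C(C)C)c(C)c1CC[C@H](CO[Si](C)(C)C(C)(C)C)/C=C/C(=O)OCC | intermediate
20 | (2E,4S)-4-{[tert-butyl(dimethyl)silyl]oxymethyl}-6-{2,6-dimethyl-3-[tri(propan-2-yl)silyloxy]phenyl}hex-2-en-1-ol | Cc1ccc(O[Si](C(C)C)(C(C)C)C(C)C)c(C)c1CC[C@H](CO[Si](C)(C)C(C)(C)C)/C=C/CO | intermediate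
21 | (2E,4S)-4-{[tert-butyl(dimethyl)silyl]oxymethyl}-6-{2,6-dimethyl-3-[tri(propan-2-yl)silyloxy]phenyl}hex-2-en-1-yl methyl carbonate | Cc1ccc(O[Si](C(C)C)(C(C)C)C(C)C)c(C)c1CC[C@H](CO[Si](C)(C)C(C)(C)C)/C=C/COC(=O)OC | intermediate
22 | (2E,4S)-4-{[tert-butyl(dimethyl)silyl]oxymethyl}-6-(3-hydroxy-2,6-dimethylphenyl)hex-2-en-1-yl methyl carbonate | Cc1ccc(O)c(C)c1CC[C@H](CO[Si](C)(C)C(C)(C)C)/C=C/COC(=O)OC | intermediate
23 | (4aS,5R,6S)-6-{[tert-butyl(dimethyl)silyl]oxymethyl}-5-ethenyl-1,4a-dimethyl-5,6,7,8-tetrahydronaphthalen-2(4aH)-one | C=C[C@@H]1[C@@H](CO[Si](C)(C)C(C)(C)C)CCC2=C(C)C(=O)C=C[C@@]12C | intermediate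
24 | (4aS,5R,6S)-6-{[tert-butyl(dimethyl)silyl]oxymethyl}-5-ethenyl-1,4a-dimethyl-4,4a,5,6,7,8-hexahydronaphthalen-2(3H)-one | C=C[C@@H]1[C@@H](CO[Si](C)(C)C(C)(C)C)CCC2=C(C)C(=O)CC[C@@]12C | intermediate
25 | lithium (4aS,5R,6S,8aS)-6-{[tert-butyl(dimethyl)silyl]oxymethyl}-5-ethenyl-1,4a-dimethyl-3,4,4a,5,6,7,8,8a-octahydronaphthalen-2-olate | C=C[C@@H]1[C@@H](CO[Si](C)(C)C(C)(C)C)CC[C@@H]2C(C)=C([O-])CC[C@@]12C.[Li+] | intermediate
26 | (4aS,5R,6S,8aS)-6-{[tert-butyl(dimethyl)silyl]oxymethyl}-5-ethenyl-1,1,4a-trimethyloctahydronaphthalen-2(1H)-one | C=C[C@@H]1[C@@H](CO[Si](C)(C)C(C)(C)C)CC[C@@H]2C(C)(C)C(=O)CC[C@@]12C | intermediate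
27 | (2R,4aS,5R,6S,8aS)-6-{[tert-butyl(dimethyl)silyl]oxymethyl}-5-ethenyl-1,1,4a-trimethyldecahydronaphthalen-2-ol | C=C[C@@H]1[C@@H](CO[Si](C)(C)C(C)(C)C)CC[C@@H]2C(C)(C)[C@H](O)CC[C@@]12C | intermediate
28 | methyl but-2-ynoate | CC#CC(=O)OC | starting material
29 | methyl (2Z)-3-iodobut-2-enoate | COC(=O)/C=C(/C)I | intermediate
30 | 9-{2-[(1R,2S,4aS,6R,8aS)-2-{[tert-butyl(dimethyl)silyl]oxymethyl}-6-hydroxy-5,5,8a-trimethyldecahydronaphthalen-1-yl]ethyl}-9-borabicyclo[3.3.1]nonane | C(C[C@@H]1[C@@H](CO[Si](C)(C)C(C)(C)C)CC[C@@H]2C(C)(C)[C@H](O)CC[C@@]12C)B3C4CCCC3CCC4 | intermediate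
31 | methyl (2Z)-5-[(1R,2S,4aS,6R,8aS)-2-{[tert-butyl(dimethyl)silyl]oxymethyl}-6-hydroxy-5,5,8a-trimethyldecahydronaphthalen-1-yl]-3-methylpent-2-enoate | COC(=O)/C=C(/C)CC[C@@H]1[C@@H](CO[Si](C)(C)C(C)(C)C)CC[C@@H]2C(C)(C)[C@H](O)CC[C@@]12C | intermediate
32 | methyl (2Z)-5-[(1R,2S,4aS,6R,8aS)-6-hydroxy-2-(hydroxymethyl)-5,5,8a-trimethyldecahydronaphthalen-1-yl]-3-methylpent-2-enoate | COC(=O)/C=C(/C)CC[C@@H]1[C@@H](CO)CC[C@@H]2C(C)(C)[C@H](O)CC[C@@]12C | intermediate
33 | methyl (2Z)-5-[(1R,2S,4aS,6R,8aS)-2-formyl-6-hydroxy-5,5,8a-trimethyldecahydronaphthalen-1-yl]-3-methylpent-2-enoate | COC(=O)/C=C(/C)CC[C@@H]1[C@@H](C=O)CC[C@@H]2C(C)(C)[C@H](O)CC[C@@]12C | target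

## Step count and least certain steps

Total: 22 steps. Longest linear sequence: 21 steps (steps 1–18 and 20–22); step 19 is a one-step side branch.

Step 15 (key step, proposed new method).
- What may go wrong: attack of the phenolate through the ortho carbon C4 instead of the para carbon C10, since both closures are six-membered and differ only in electronic weight and steric surroundings. Loss of a β-hydrogen from C8 in the π-allyl complex would lead to diene formation. Intermolecular allylation at oxygen or at the free C2 position is possible if dilution is insufficient. An unfavourable pairing of the ligand with the C8 bias would erode C9/C10 diastereoselectivity; which ligand enantiomer is the matched one cannot be predicted with confidence, so both antipodes and an achiral bisphosphine are the first things to try.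
- Fallback (known chemistry, reversed polarity; sets out from 16 and comes back at 23): Swern oxidation of 16 to 18 and Wittig reaction with the ylide from (2-trimethylsilylethyl)triphenylphosphonium iodide give the C12 allyltrimethylsilane F1. Buffered Bu4NF (as in step 14) removes the aryl silyl group to give the free phenol allylsilane F2. PhI(OAc)2 in (CF3)2CHOH/CH2Cl2 at −20 °C then oxidises the phenol to a phenoxenium ion whose para carbon C10 is captured by the γ-carbon C9 of the allylsilane (oxidative Hosomi–Sakurai allylation). This closes ring B through the same chair and releases the vinyl group of 23.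

Step 16.
- What may go wrong: hydride delivery to the carbonyl carbon instead of C1, further reduction of the tetrasubstituted enone, or sluggish conversion of the weakly electrophilic cross-conjugated dienone.
- Fallback (sets out from 23 and comes back at 26): the vinyl group is masked by bromine addition (pyridinium tribromide, CH2Cl2, −78 → 0 °C) to give the 11,12-dibromide F3. H2 with RhCl(PPh3)3 in benzene then saturates only the disubstituted C1=C2 bond, giving the dihydro dibromide F4. Li (5 equiv)/NH3 with t-BuOH followed by MeI both regenerates the vinyl group by reductive elimination and carries out the reductive methylation, giving 26 directly.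

Step 17.
- What may go wrong: proton exchange between enolate 25 and product ketone, with loss of regiochemical integrity and methylation at C2 or polymethylation; over-reduction of the carbonyl group; O-methylation.
- Fallback (sets out from 24 and comes back at 26): the enolate from Li/NH3 reduction is trapped with Me3SiCl/Et3N after evaporation of ammonia and isolated as the trimethylsilyl enol ether F5. MeLi in THF at 0 °C regenerates lithium enolate 25 free of ammonia and proton donors, and MeI with DMPU alkylates C4 to give 26.

Step 20.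
- What may go wrong: slow transmetalation or protodeboronation of the alkylborane, consumption of the borane by the free hydroxyl, or Z to E isomerisation of 29 or of the product on palladium.
- Fallback (sets out from 27 and comes back at 31): hydroboration with 9-BBN and oxidative work-up (NaOH, H2O2) gives the C12 primary alcohol F6. I2, PPh3 and imidazole at 0 °C convert the primary hydroxyl selectively into the C12 iodide F7. A nickel-catalysed reductive cross-electrophile coupling of F7 with 29 (NiCl2(MeOCH2CH2OMe), 4,4′-di-tert-butyl-2,2′-bipyridine, Mn powder, DMA, rt) tolerates the free hydroxyl and should form the C12–C13 bond through an alkyl radical to give 31.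

## Further compounds

F1 | step 15 | {3-[(3S)-3-{[tert-butyl(dimethyl)silyl]oxymethyl}-6-(trimethylsilyl)hex-4-en-1-yl]-2,4-dimethylphenoxy}tri(propan-2-yl)silane (E/Z mixture) | Cc1ccc(O[Si](C(C)C)(C(C)C)C(C)C)c(C)c1CC[C@H](CO[Si](C)(C)C(C)(C)C)C=CC[Si](C)(C)C
F2 | step 15 | 3-[(3S)-3-{[tert-butyl(dimethyl)silyl]oxymethyl}-6-(trimethylsilyl)hex-4-en-1-yl]-2,4-dimethylphenol (E/Z mixture) | Cc1ccc(O)c(C)c1CC[C@H](CO[Si](C)(C)C(C)(C)C)C=CC[Si](C)(C)C
F3 | step 16 | (4aS,5R,6S)-6-{[tert-butyl(dimethyl)silyl]oxymethyl}-5-(1,2-dibromoethyl)-1,4a-dimethyl-5,6,7,8-tetrahydronaphthalen-2(4aH)-one (C11 epimers) | BrCC(Br)[C@@H]1[C@@H](CO[Si](C)(C)C(C)(C)C)CCC2=C(C)C(=O)C=C[C@@]12C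
F4 | step 16 | (4aS,5R,6S)-6-{[tert-butyl(dimethyl)silyl]oxymethyl}-5-(1,2-dibromoethyl)-1,4a-dimethyl-4,4a,5,6,7,8-hexahydronaphthalen-2(3H)-one (C11 epimers) | BrCC(Br)[C@@H]1[C@@H](CO[Si](C)(C)C(C)(C)C)CCC2=C(C)C(=O)CC[C@@]12C
F5 | step 17 | {[(4aS,5R,6S,8aS)-6-{[tert-butyl(dimethyl)silyl]oxymethyl}-5-ethenyl-1,4a-dimethyl-3,4,4a,5,6,7,8,8a-octahydronaphthalen-2-yl]oxy}trimethylsilane | C=C[C@@H]1[C@@H](CO[Si](C)(C)C(C)(C)C)CC[C@@H]2C(C)=C(O[Si](C)(C)C)CC[C@@]12C
F6 | step 20 | (2R,4aS,5R,6S,8aS)-6-{[tert-butyl(dimethyl)silyl]oxymethyl}-5-(2-hydroxyethyl)-1,1,4a-trimethyldecahydronaphthalen-2-ol | OCC[C@@H]1[C@@H](CO[Si](C)(C)C(C)(C)C)CC[C@@H]2C(C)(C)[C@H](O)CC[C@@]12C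
F7 | step 20 | (2R,4aS,5R,6S,8aS)-6-{[tert-butyl(dimethyl)silyl]oxymethyl}-5-(2-iodoethyl)-1,1,4a-trimethyldecahydronaphthalen-2-ol | ICC[C@@H]1[C@@H](CO[Si](C)(C)C(C)(C)C)CC[C@@H]2C(C)(C)[C@H](O)CC[C@@]12C
A1 | alternative 1 | andrographolide, (3E,4S)-3-{2-[(1R,4aS,5R,6R,8aS)-6-hydroxy-5-(hydroxymethyl)-5,8a-dimethyl-2-methylidenedecahydronaphthalen-1-yl]ethylidene}-4-hydroxyoxolan-2-one | C[C@@]12CC[C@H]([C@@]([C@H]1CCC(=C)[C@H]2C/C=C/3\[C@@H](COC3=O)O)(C)CO)O
A2 | alternative 1 | methyl (2Z)-5-[(1R,2S,4aS,6R,8aS)-6-{[tert-butyl(dimethyl)silyl]oxy}-2-(dimethoxymethyl)-5,5,8a-trimethyldecahydronaphthalen-1-yl]-3-methylpent-2-enoate | COC(=O)/C=C(/C)CC[C@@H]1[C@@H](C(OC)OC)CC[C@@H]2C(C)(C)[C@H](O[Si](C)(C)C(C)(C)C)CC[C@@]12C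
A3 | alternative 2 | methyl (2E,6R,8E,10E)-6,12-bis{[tert-butyl(dimethyl)silyl]oxy}-3,7,7-trimethyldodeca-2,8,10-trienoate | COC(=O)/C=C(\C)CC[C@@H](O[Si](C)(C)C(C)(C)C)C(C)(C)/C=C/C=C/CO[Si](C)(C)C(C)(C)C
A4 | alternative 2 | methyl (1R,2R,4aS,6R,8aR)-6-{[tert-butyl(dimethyl)silyl]oxy}-2-({[tert-butyl(dimethyl)silyl]oxy}methyl)-5,5,8a-trimethyl-1,2,4a,5,6,7,8,8a-octahydronaphthalene-1-carboxylate | COC(=O)[C@@H]1[C@H](CO[Si](C)(C)C(C)(C)C)C=C[C@@H]2C(C)(C)[C@H](O[Si](C)(C)C(C)(C)C)CC[C@@]12C
A5 | alternative 3 | (4S)-4-{[tert-butyl(dimethyl)silyl]oxymethyl}-2-methylcyclohex-2-en-1-one | CC1=C[C@@H](CO[Si](C)(C)C(C)(C)C)CCC1=O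
A6 | alternative 3 | (2S,3R,4S)-3-(but-3-en-1-yl)-4-{[tert-butyl(dimethyl)silyl]oxymethyl}-2-methyl-2-(3-oxopentyl)cyclohexan-1-one | C=CCC[C@@H]1[C@@H](CO[Si](C)(C)C(C)(C)C)CCC(=O)[C@@]1(C)CCC(=O)CC
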